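**Retrosynthetic overview**
- Naamidine E is cut at the exocyclic amidine C–N bond into the free 2-aminoimidazole hydroquinone 21 and 1-methylparabanic acid 22; 21 comes from the Boc/bis-MOM imidazole 20 by one acid step.
- The imidazole of 20 is opened at N1–C5 to the propargylguanidine 18. The strategy rests on this mapping: N3, C4 and the C4 4-methoxybenzyl arm are the nitrogen, α-carbon and side chain of O-methyltyrosine, and C5 with its benzylic CH2 are the two carbons of an aryl alkyne.
- 18 is cut at the guanidine C–N bond into amine 13 and N-Boc-N'-methylthiourea 16; 13 is cut at the aryl–alkyne bond into the tyrosine-derived propargylamine 7 and aryl iodide 12 (from 2,3-dimethoxybenzoquinone).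
- Ring order: both benzene rings and the parabanic ring are bought; the imidazole is the only ring formed (step 11), and the dehydrohydantoin is attached last (step 13).

Key step: step 11

Remark: 2,3-dimethoxy-1,4-benzoquinone is taken as purchasable; the S descriptors of the tyrosine-derived compounds up to 19 only record their origin, since this centre becomes the sp2 carbon C4 in step 11.

**Route**

Step 1
Reactants: 1 N-Boc-O-methyl-L-tyrosine
Product: 2 tert-butyl N-[(2S)-1-[methoxy(methyl)amino]-3-(4-methoxyphenyl)-1-oxopropan-2-yl]carbamate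
Conditions: MeNHOMe·HCl, EDC·HCl, HOBt, N-methylmorpholine, CH2Cl2, 0 °C to rt
Reagents that add atoms: N,O-dimethylhydroxylamine hydrochloride, CNOC.Cl
Why: Carbodiimide amide coupling of a urethane-protected amino acid should give the Weinreb amide with the Boc group untouched.

Step 2
Reactants: 2 Weinreb amide
Product: 3 tert-butyl N-[(2S)-1-(4-methoxyphenyl)-3-oxopropan-2-yl]carbamate (N-Boc-O-methyl-L-tyrosinal)
Conditions: LiAlH4, THF, 0 °C; then aq. potassium sodium tartrate; used crude
Reagents that add atoms: none
Why: Weinreb amide reduction (Fehrentz–Castro) stops at the aldehyde oxidation level because the chelated aluminate collapses only on work-up.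

Step 3
Reactants: 3 N-Boc-O-methyl-L-tyrosinal; 4 dimethyl (1-diazo-2-oxopropyl)phosphonate
Product: 6 tert-butyl N-[(2S)-1-(4-methoxyphenyl)but-3-yn-2-yl]carbamate, via dimethyl (diazomethyl)phosphonate 5 (not isolated)
Conditions: K2CO3, MeOH, 0 °C to rt
Reagents that add atoms: none
Why: Ohira–Bestmann (Seyferth–Gilbert) homologation, in which methanolysis of 4 releases 5, its anion olefinates the aldehyde and loss of N2 with 1,2-hydrogen shift gives the terminal alkyne; partial epimerization would be without consequence.

Step 4
Reactants: 6 Boc-protected propargylamine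
Product: 7 (2S)-1-(4-methoxyphenyl)but-3-yn-2-amine hydrochloride
Conditions: HCl (4 M in 1,4-dioxane), rt
Reagents that add atoms: hydrogen chloride, Cl
Why: Acidolysis of the tert-butyl carbamate, done before any MOM ether is present, should leave the terminal alkyne and the anisole untouched.

Step 5
Reactants: 8 2,3-dimethoxy-1,4-benzoquinone
Product: 9 2,3-dimethoxybenzene-1,4-diol
Conditions: H2 (1 atm), Pd/C, EtOAc, rt; filtered and concentrated under N2
Reagents that add atoms: none
Why: Catalytic hydrogenation of a benzoquinone to its hydroquinone is fast and forms no by-product.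

Step 6
Reactants: 9 2,3-dimethoxybenzene-1,4-diol
Product: 10 2,3-dimethoxy-1,4-bis(methoxymethoxy)benzene
Conditions: MOMCl, iPr2NEt, CH2Cl2, 0 °C to rt, N2
Reagents that add atoms: chloromethyl methyl ether, COCCl
Why: Williamson-type O-alkylation of both phenols with the reactive α-chloro ether protects the hydroquinone against oxidation and installs the directing groups for step 7.

Step 7
Reactants: 10 bis-MOM ether
Product: 12 1-iodo-3,4-dimethoxy-2,5-bis(methoxymethoxy)benzene, via aryllithium 11 (not isolated)
Conditions: n-BuLi (1.1 equiv), THF, −78 to 0 °C; then I2, THF, −78 °C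
Reagents that add atoms: iodine, II
Why: Directed ortho-metalation by the MOM ether at one of the two equivalent ring C–H positions followed by iodine quench gives the mono-iodide without acid that would endanger the acetals.

Step 8
Reactants: 7 propargylamine hydrochloride; 12 aryl iodide
Product: 13 (2S)-4-[3,4-dimethoxy-2,5-bis(methoxymethoxy)phenyl]-1-(4-methoxyphenyl)but-3-yn-2-amine
Conditions: Pd(PPh3)2Cl2 (5 mol %), CuI (10 mol %), Et3N, DMF, degassed, rt to 50 °C
Reagents that add atoms: none
Why: Sonogashira coupling of a terminal alkyne with an aryl iodide tolerates a free propargylic primary amine, and coupling at this stage avoids any later acid treatment in the presence of the MOM ethers.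

Step 9
Reactants: 14 tert-butyl carbamate; 15 methyl isothiocyanate
Product: 16 tert-butyl N-(methylcarbamothioyl)carbamate (N-Boc-N'-methylthiourea)
Conditions: NaH, THF, 0 °C to rt; then AcOH
Reagents that add atoms: none
Why: Addition of the carbamate anion to the isothiocyanate carbon fixes the Boc group and the methyl group on different nitrogens without ambiguity.

Step 10
Reactants: 13 arylalkynyl amine; 16 N-Boc-N'-methylthiourea
Product: 18 tert-butyl N-[[[(2S)-4-[2,5-bis(methoxymethoxy)-3,4-dimethoxyphenyl]-1-(4-methoxyphenyl)but-3-yn-2-yl]amino](methylamino)methylidene]carbamate, via N-Boc-N'-methylcarbodiimide 17 (not isolated)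
Conditions: EDC·HCl, iPr2NEt, CH2Cl2, 0 °C to rt
Reagents that add atoms: none
Why: Carbodiimide-driven desulfurization of the acylthiourea gives the electrophilic acylcarbodiimide 17, which the primary amine captures in a metal-free guanylation that cannot activate the alkyne prematurely.

Step 11
Reactants: 18 propargylguanidine
Product: 20 tert-butyl N-[5-[[2,5-bis(methoxymethoxy)-3,4-dimethoxyphenyl]methyl]-4-[(4-methoxyphenyl)methyl]-1-methylimidazol-2-yl]carbamate, via 5-arylidene-2-iminoimidazolidine 19 (not isolated)
Conditions: AgNO3 (20 mol %), MeCN, rt, dark; then DBU (0.5 equiv), 40 °C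
Reagents that add atoms: none
Why: AgNO3 binds the aryl alkyne as a π-acid and the N-methyl nitrogen of the acylguanidine adds anti to the alkyne carbon attached to the tyrosine α-carbon, forming N1–C5; protodeargentation gives the (Z)-ene-guanidine 19, and a base-assisted 1,3-prototropic shift of the C4 hydrogen to the exocyclic carbon aromatizes the ring and turns the arylidene into the benzyl arm. The closest known reaction type is the silver-promoted hydroamination of Boc-protected propargylguanidines bearing aryl alkynes, which gives 2-aminoimidazoles after isomerization. The imidazole, the only ring formed, closes in the 5-exo-dig mode. No stereocentre is created, and the tyrosine-derived centre is consumed on aromatization. The step needs exo rather than 6-endo closure and attack by the N-methyl nitrogen rather than the Boc-bearing nitrogen or the carbamate oxygen; the first is expected from the exo preference of silver with this substrate class, the second from the weak nucleophilicity of the carbamate-bearing imino nitrogen of a mono-acylated guanidine compared with the amine-like N-methylamino nitrogen. Since the ring-closing nitrogen already carries the methyl group, N1-methylation next to the C5 benzyl arm follows from connectivity and needs no separate alkylation.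

Step 12
Reactants: 20 Boc/bis-MOM imidazole
Product: 21 2-amino-5-(2,5-dihydroxy-3,4-dimethoxybenzyl)-4-(4-methoxybenzyl)-1-methylimidazole hydrochloride
Conditions: HCl (3 M in MeOH), 40 °C, argon; evaporation
Reagents that add atoms: hydrogen chloride, Cl
Why: Acidolysis of the carbamate and acid-catalysed methanolysis of both aryl MOM acetals should occur in one operation, and the salt form protects the aminoimidazole hydroquinone against air oxidation.

Step 13
Reactants: 21 aminoimidazole hydroquinone hydrochloride; 22 1-methylimidazolidine-2,4,5-trione (1-methylparabanic acid)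
Product: 24 naamidine E, via O-silyl imidate 23 (not isolated)
Conditions: 22, N,O-bis(trimethylsilyl)acetamide, MeCN, reflux; then 21, Et3N, PhMe, reflux, argon; MeOH quench
Reagents that add atoms: none
Why: Silylation turns the N3–H/C4=O lactam of 22 into an O-silyl imidate whose C4 is attacked by the exocyclic amine, and loss of trimethylsilanol gives the amidine, a condensation established for naamine-type 2-aminoimidazoles with free phenols; any adventitious phenol silyl ether would be cleaved by the methanol quench.

**Compound list**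
1 | N-Boc-O-methyl-L-tyrosine | COc1ccc(C[C@H](NC(=O)OC(C)(C)C)C(=O)O)cc1 | starting material
2 | tert-butyl N-[(2S)-1-[methoxy(methyl)amino]-3-(4-methoxyphenyl)-1-oxopropan-2-yl]carbamate | COc1ccc(C[C@H](NC(=O)OC(C)(C)C)C(=O)N(C)OC)cc1 | intermediate
3 | tert-butyl N-[(2S)-1-(4-methoxyphenyl)-3-oxopropan-2-yl]carbamate | COc1ccc(C[C@H](NC(=O)OC(C)(C)C)C=O)cc1 | intermediate
4 | dimethyl (1-diazo-2-oxopropyl)phosphonate | COP(=O)(OC)C(=[N+]=[N-])C(C)=O | starting material
5 | dimethyl (diazomethyl)phosphonate | COP(=O)(OC)C=[N+]=[N-] | intermediate (not isolated)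
6 | tert-butyl N-[(2S)-1-(4-methoxyphenyl)but-3-yn-2-yl]carbamate | COc1ccc(C[C@H](NC(=O)OC(C)(C)C)C#C)cc1 | intermediate
7 | (2S)-1-(4-methoxyphenyl)but-3-yn-2-amine hydrochloride | COc1ccc(C[C@H](N)C#C)cc1.Cl | intermediate
8 | 2,3-dimethoxy-1,4-benzoquinone | COC1=C(OC)C(=O)C=CC1=O | starting material
9 | 2,3-dimethoxybenzene-1,4-diol | COc1c(O)ccc(O)c1OC | intermediate
10 | 2,3-dimethoxy-1,4-bis(methoxymethoxy)benzene | COCOc1ccc(OCOC)c(OC)c1OC | intermediate
11 | [3,4-dimethoxy-2,5-bis(methoxymethoxy)phenyl]lithium | [Li]c1cc(OCOC)c(OC)c(OC)c1OCOC | intermediate (not isolated)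
12 | 1-iodo-3,4-dimethoxy-2,5-bis(methoxymethoxy)benzene | Ic1cc(OCOC)c(OC)c(OC)c1OCOC | intermediate
13 | (2S)-4-[3,4-dimethoxy-2,5-bis(methoxymethoxy)phenyl]-1-(4-methoxyphenyl)but-3-yn-2-amine | COc1ccc(C[C@H](N)C#Cc2cc(OCOC)c(OC)c(OC)c2OCOC)cc1 | intermediate
14 | tert-butyl carbamate | CC(C)(C)OC(N)=O | starting material
15 | methyl isothiocyanate | CN=C=S | starting material
16 | tert-butyl N-(methylcarbamothioyl)carbamate | CNC(=S)NC(=O)OC(C)(C)C | intermediate
17 | tert-butyl N-[(methylimino)methylidene]carbamate | CN=C=NC(=O)OC(C)(C)C | intermediate (not isolated)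
18 | tert-butyl N-[[[(2S)-4-[2,5-bis(methoxymethoxy)-3,4-dimethoxyphenyl]-1-(4-methoxyphenyl)but-3-yn-2-yl]amino](methylamino)methylidene]carbamate | COc1ccc(C[C@H](NC(=NC(=O)OC(C)(C)C)NC)C#Cc2cc(OCOC)c(OC)c(OC)c2OCOC)cc1 | intermediate
19 | tert-butyl N-[(4S,5Z)-5-[[2,5-bis(methoxymethoxy)-3,4-dimethoxyphenyl]methylidene]-4-[(4-methoxyphenyl)methyl]-1-methylimidazolidin-2-ylidene]carbamate | COc1ccc(C[C@@H]2NC(=NC(=O)OC(C)(C)C)N(C)/C2=C\c3cc(OCOC)c(OC)c(OC)c3OCOC)cc1 | intermediate (not isolated)
20 | tert-butyl N-[5-[[2,5-bis(methoxymethoxy)-3,4-dimethoxyphenyl]methyl]-4-[(4-methoxyphenyl)methyl]-1-methylimidazol-2-yl]carbamate | COc1ccc(Cc2nc(NC(=O)OC(C)(C)C)n(C)c2Cc2cc(OCOC)c(OC)c(OC)c2OCOC)cc1 | intermediate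
21 | 2-amino-5-(2,5-dihydroxy-3,4-dimethoxybenzyl)-4-(4-methoxybenzyl)-1-methylimidazole hydrochloride | COc1ccc(Cc2nc(N)n(C)c2Cc2cc(O)c(OC)c(OC)c2O)cc1.Cl | intermediate
22 | 1-methylimidazolidine-2,4,5-trione | CN1C(=O)NC(=O)C1=O | starting material
23 | 1-methyl-4-(trimethylsilyloxy)imidazole-2,5-dione | CN1C(=O)N=C(O[Si](C)(C)C)C1=O | intermediate (not isolated)
24 | naamidine E | COc1ccc(Cc2nc(NC3=NC(=O)N(C)C3=O)n(C)c2Cc2cc(O)c(OC)c(OC)c2O)cc1 | target

**Step count**
Total: 13 steps. Longest linear sequence: 9 steps (1, 2, 3, 4, 8, 10, 11, 12, 13).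

**Steps most likely to fail**

Step 11. Ring closure through the Boc-bearing nitrogen or the carbamate oxygen, 6-endo attack at the aryl-bearing alkyne carbon favoured by the electron-rich arene, or stalling before the prototropic shift could each divert the material. The fallback sets out from 13 and returns at 21; it builds the ring from an amidine that has only one nitrogen able to close and adds the 2-amino group afterwards. Amine 13 would be condensed with ethyl N-methylformimidate tetrafluoroborate (from N-methylformamide and Et3OBF4) to the N-methylformamidine F1. Cyclization of F1 with AgNO3 or Cs2CO3 in DMSO, a 5-exo-dig closure of an N-propargylamidine, should give after isomerization the C2-unsubstituted 1-methylimidazole F2. Lithiation of F2 at C2 (n-BuLi, THF, −78 °C) and quench with TsN3 would give the 2-azidoimidazole F3, hydrogenation (H2, Pd/C) the bis-MOM 2-aminoimidazole F4, and HCl in MeOH then gives 21.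

Step 13. Air oxidation of the free hydroquinone during the hot condensation, or attack at the wrong carbonyl, could erode the last step. The fallback sets out from 21 and returns at 24; it masks the phenols during the condensation. Silylation of 21 with TBSCl and imidazole in DMF would give the bis-TBS ether F5 as the free amine. Condensation of F5 with 23 as in step 13 should give the bis-TBS naamidine F6, and Et3N·3HF in THF at 0 °C would release 24 under conditions that are neither aqueous acid nor strong base.

Step 8. Sequestration of copper and palladium by the free primary amine and oxidative alkyne homocoupling (Glaser), made worse by slow oxidative addition of the electron-rich iodide, could limit the coupling. The fallback sets out from 7 and returns at 18; it reverses the order of guanylation and coupling. Amine salt 7 would be guanylated with 16, EDC·HCl and iPr2NEt to the terminal-alkyne propargylguanidine F7, and Sonogashira coupling of the non-basic acylguanidine F7 with 12 (Pd(PPh3)2Cl2, CuI, Et3N, DMF, rt) then gives 18.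

**Further compounds**
F1 | step 11 | N-[(2S)-4-[3,4-dimethoxy-2,5-bis(methoxymethoxy)phenyl]-1-(4-methoxyphenyl)but-3-yn-2-yl]-N'-methylformamidine | COc1ccc(C[C@H](N=CNC)C#Cc2cc(OCOC)c(OC)c(OC)c2OCOC)cc1
F2 | step 11 | 5-[[2,5-bis(methoxymethoxy)-3,4-dimethoxyphenyl]methyl]-4-[(4-methoxyphenyl)methyl]-1-methylimidazole | COc1ccc(Cc2ncn(C)c2Cc2cc(OCOC)c(OC)c(OC)c2OCOC)cc1
F3 | step 11 | 2-azido-5-[[2,5-bis(methoxymethoxy)-3,4-dimethoxyphenyl]methyl]-4-[(4-methoxyphenyl)methyl]-1-methylimidazole | COc1ccc(Cc2nc(N=[N+]=[N-])n(C)c2Cc2cc(OCOC)c(OC)c(OC)c2OCOC)cc1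
F4 | step 11 | 5-[[2,5-bis(methoxymethoxy)-3,4-dimethoxyphenyl]methyl]-4-[(4-methoxyphenyl)methyl]-1-methylimidazol-2-amine | COc1ccc(Cc2nc(N)n(C)c2Cc2cc(OCOC)c(OC)c(OC)c2OCOC)cc1
F5 | step 13 | 5-[[2,5-bis(tert-butyldimethylsilyloxy)-3,4-dimethoxyphenyl]methyl]-4-[(4-methoxyphenyl)methyl]-1-methylimidazol-2-amine | COc1ccc(Cc2nc(N)n(C)c2Cc2cc(O[Si](C)(C)C(C)(C)C)c(OC)c(OC)c2O[Si](C)(C)C(C)(C)C)cc1
F6 | step 13 | naamidine E bis(tert-butyldimethylsilyl) ether | COc1ccc(Cc2nc(NC3=NC(=O)N(C)C3=O)n(C)c2Cc2cc(O[Si](C)(C)C(C)(C)C)c(OC)c(OC)c2O[Si](C)(C)C(C)(C)C)cc1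
F7 | step 8 | tert-butyl N-[[[(2S)-1-(4-methoxyphenyl)but-3-yn-2-yl]amino](methylamino)methylidene]carbamate | COc1ccc(C[C@H](NC(=NC(=O)OC(C)(C)C)NC)C#C)cc1
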